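**Retrosynthetic overview** (target numbering: ring A = C1–C5, C10; ring B = C5–C10; C17 on C8, C20 on C9, C18 = ester carbon and C19 = methyl on C4, side chain C11–C15 with C16 on C13)
1. End game: the C2 ketone comes from allylic oxidation of the Δ1(10) alkene and the C15 alcohol from a silyl ether.
2. Ring A (formed last): exo-selective Diels–Alder reaction of methacrolein with the diene C5=C10–C1=C2 (bonds C4–C5 and C2–C3; sets C4 and C5), then CHO → CO2Me.
3. Until ring A is in place, C20 and C6 stay joined through a sulfur atom (2-thiabicyclo[2.2.2]octane); Raney nickel then turns them into the C9 methyl and the C6 methylene.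
4. Ring B (formed second, key disconnection): [4+2] cycloaddition of (E)-crotonaldehyde (C7, C8, C17) with a 4-silyloxy-2H-thiopyran, forming C6–C7 and C8–C9. Enabling feature: in ring B the quaternary C9 carries a methyl (C20) cis to the C8 methyl, C6 is an unsubstituted CH2 and C10 is sp2, so C20 and C6 can be tied through sulfur into the six-membered ring S–C20–C9=C10–C5=C6 (formed first), which locks the diene s-cis with C20 "inside".
5. The thiopyran comes from thian-4-one; C9–C11 is made by enolate alkylation with the C11–C15 iodide derived from (R)-citronellol (source of C13).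

Key step: step 7

The enantiomer of the oxazaborolidinium catalyst that leaves the Re face of C3 of crotonaldehyde open is used in step 7 and, as a separate choice, the matched enantiomer in step 11 (Corey pre-transition-state model for methacrolein).

Remark on names: bicyclic intermediates are numbered S2, C3 (= C20), C4 (= C9), C5 (= C10), C6 (= C5), C7, C8, C1 (= C6 of the target); endo = on the side of the C5–C6 bridge, exo = on the side of the S2–C3 bridge.

**Route**

Step 1
Reactants: 1 (R)-citronellol
Product: 2 (R)-citronellyl tert-butyldiphenylsilyl ether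
Conditions: t-BuPh2SiCl, imidazole, DMF, rt
Reagents that add atoms: tert-butyl(chloro)diphenylsilane, CC(C)(C)[Si](Cl)(c1ccccc1)c1ccccc1
Why: Imidazole-promoted silylation of a primary alcohol is routine and gives a protecting group that survives every later step, while the C13 stereocentre, which comes from the chiral pool, is not involved.

Step 2
Reactants: 2 (R)-citronellyl tert-butyldiphenylsilyl ether
Product: 4 (4R)-6-silyloxy-4-methylhexanoic acid, via aldehyde 3 (not isolated)
Conditions: O3, MeCN/H2O (9:1), 0 °C; then NaClO2, NaH2PO4, same flask, 0 °C → rt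
Reagents that add atoms: ozone, [O-][O+]=O; sodium chlorite, [Na+].[O-]Cl=O
Why: Ozonolysis of the trisubstituted alkene in wet acetonitrile gives the aldehyde and acetone directly and Pinnick–Lindgren chlorite oxidation in the same flask gives the acid, with the hydrogen peroxide from the ozonolysis acting as hypochlorite scavenger; no stereocentre is touched.

Step 3
Reactants: 4 (4R)-6-silyloxy-4-methylhexanoic acid
Product: 6 (3S)-5-iodo-3-methylpentyl tert-butyldiphenylsilyl ether, via acyl hypoiodite 5 (not isolated)
Conditions: PhI(OAc)2, I2, cyclohexane, hν (tungsten lamp), reflux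
Reagents that add atoms: iodine, II
Why: Suárez iododecarboxylation (photolysis of the acyl hypoiodite, a Hunsdiecker-type radical decarboxylation) excises one carbon and leaves the primary iodide that will be C11, the remote C13 centre being unaffected.

Step 4
Reactants: 7 thian-4-one
Product: 9 2,3-dihydro-4H-thiopyran-4-one, via 2-chlorothian-4-one 8 (not isolated)
Conditions: N-chlorosuccinimide (1.05 equiv), pyridine (1.1 equiv), CH2Cl2, 0 °C → rt
Reagents that add atoms: none
Why: Chlorination α to sulfur by N-chlorosuccinimide (Pummerer-type) followed by pyridine-mediated loss of HCl is the known dehydrogenation of thian-4-one to the vinylogous thioester.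

Step 5
Reactants: 9 2,3-dihydro-4H-thiopyran-4-one; 6 (3S)-5-iodo-3-methylpentyl tert-butyldiphenylsilyl ether
Product: 11 3-alkyl-2,3-dihydro-4H-thiopyran-4-one (both C3 epimers), via lithium enolate 10 (not isolated)
Conditions: LiN(iPr)2 (1.05 equiv), THF, −78 °C; then 6, DMPU, −78 → −30 °C
Reagents that add atoms: none
Why: Kinetic α′-deprotonation of the vinylogous thioester and SN2 alkylation of the enolate (Stork–Danheiser-type alkylation) form the C9–C11 bond; the new centre at C9 is formed without control, which does not matter because it becomes sp2 in step 6.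

Step 6
Reactants: 11 3-alkyl-2,3-dihydro-4H-thiopyran-4-one
Product: 12 3-alkyl-4-(tert-butyldimethylsilyloxy)-2H-thiopyran
Conditions: t-BuMe2SiOTf (1.2 equiv), Et3N (2 equiv), CH2Cl2, 0 °C
Reagents that add atoms: tert-butyldimethylsilyl trifluoromethanesulfonate, CC(C)(C)[Si](C)(C)OS(=O)(=O)C(F)(F)F
Why: Soft enolisation with a silyl triflate and an amine can remove only the hydrogen on C9 and gives the cross-conjugated silyl dienol ether, the known way to 4-silyloxy-2H-thiopyrans, so both C9 epimers of 11 converge on one diene.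

Step 7
Reactants: 12 3-alkyl-4-(tert-butyldimethylsilyloxy)-2H-thiopyran; 13 (E)-crotonaldehyde
Product: 15 (1R,4R,7S,8R)-4-alkyl-8-methyl-5-oxo-2-thiabicyclo[2.2.2]octane-7-carbaldehyde (7-CHO endo; 8-CH3 exo), via silyl enol ether cycloadduct 14 (not isolated)
Conditions: 13 (3 equiv), 3,3-diphenyl-1-(2-methylphenyl)tetrahydro-1H,3H-pyrrolo[1,2-c][1,3,2]oxazaborole·HNTf2 (20 mol %, enantiomer chosen for the configuration of 15), CH2Cl2, −78 → −40 °C; then 1 M HCl, THF, 0 °C
Reagents that add atoms: none
Why: Proposed new method: the oxazaborolidinium-bound (E)-enal is attacked at its β-carbon by C9 of the diene, the terminus made nucleophilic both by the silyloxy group on C10 and by the sulfur on C6, while C7 closes onto C6 in an asynchronous concerted [4+2] cycloaddition (limiting case: Mukaiyama–Michael addition followed by closure of the enolate onto the thionium ion), so that C8–C9 and C6–C7 are formed in one operation from a monocyclic diene with a single stereocentre. The closest known reactions are the thermal and Lewis-acid-promoted Diels–Alder reactions of 4-silyloxy-2H-thiopyrans used as cis-diene equivalents and the oxazaborolidinium-catalysed Diels–Alder reactions of 2-silyloxy-1,3-dienes with α,β-enals; their combination on a thiopyran with a fully substituted terminus is new. Ring B closes as the six-membered ring C5–C6–C7–C8–C9–C10 by suprafacial addition to both diene termini and is held as a 2-thiabicyclo[2.2.2]octene. At C9 the thiopyran ring holds C20 inside and the side chain outside, so no diene geometry has to be controlled; at C8 the endo position of the formyl group puts the methyl of the (E)-enal exo, on the side of the S–CH2 bridge and therefore cis to C20 and trans to C11; the absolute sense comes from the catalyst, which leaves the Re face of C3 of the enal open; C6 and C7 are temporary centres. The step needs regioselectivity (C9 to the β-carbon), secured by the two donor groups acting in the same direction, endo selectivity, secured by the Lewis-acid-bound carbonyl on a cyclic diene, and face selectivity, secured by the catalyst.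

Step 8
Reactants: 15 keto aldehyde
Product: 16 (1S,4R,8R)-4-alkyl-8-methyl-2-thiabicyclo[2.2.2]octan-5-one
Conditions: RhCl(PPh3)3 (1.1 equiv), toluene, 110 °C
Reagents that add atoms: none
Why: Tsuji–Wilkinson decarbonylation (oxidative addition into the formyl C–H bond, CO extrusion and C–H reductive elimination) removes the activating group and turns C7 into the methylene of the target, the hindered ketone and the silyl ether being inert.

Step 9
Reactants: 16 bicyclic ketone
Product: 18 enol triflate (C10–OTf; C5=C10), via potassium enolate 17 (not isolated)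
Conditions: KN(SiMe3)2 (1.1 equiv), THF, −78 °C; then PhNTf2 (1.2 equiv), −78 → −20 °C
Reagents that add atoms: N-phenylbis(trifluoromethanesulfonimide), O=S(=O)(N(c1ccccc1)S(=O)(=O)C(F)(F)F)C(F)(F)F
Why: Because C9 is quaternary the ketone can enolise only toward C5, so deprotonation at −78 °C and O-sulfonylation with PhNTf2 (enol triflate formation) give one regioisomer, the low temperature keeping the β-thio enolate from eliminating.

Step 10
Reactants: 18 enol triflate
Product: 19 (1S,4R,8R)-4-alkyl-5-ethenyl-8-methyl-2-thiabicyclo[2.2.2]oct-5-ene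
Conditions: Bu3SnCH=CH2 (1.5 equiv), Pd(PPh3)4 (5 mol %), LiCl (3 equiv), THF, 65 °C
Reagents that add atoms: tributyl(vinyl)stannane, C=C[Sn](CCCC)(CCCC)CCCC
Why: Stille cross-coupling of the enol triflate in the presence of LiCl introduces C1 and C2 as a vinyl group and thereby creates the semicyclic diene C5=C10–C1=C2.

Step 11
Reactants: 19 vinyl diene; 20 methacrolein
Product: 21 thia-bridged Δ1(10)-octalin aldehyde (4β-CHO; 4α-CH3; 5β-H; sulfur joining C6 and C20 on the α face)
Conditions: 20 (5 equiv), 3,3-diphenyl-1-(2-methylphenyl)tetrahydro-1H,3H-pyrrolo[1,2-c][1,3,2]oxazaborole·HNTf2 (20 mol %, enantiomer matched to 19), CH2Cl2, −78 → −40 °C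
Reagents that add atoms: none
Why: Lewis-acid-catalysed Diels–Alder reaction of a 1-vinylcycloalkene-type diene with methacrolein closes ring A with the usual ortho regiochemistry (bonds C4–C5 and C2–C3), the formyl group exo so that it ends cis to H5, and the dienophile on the diene face syn to the sulfur bridge, which is the open face because sulfur carries no hydrogen whereas C7 and C8 present endo hydrogens to the other face and which is also the face selected by the matched catalyst; C4 and C5 are thus set relative to C9.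

Step 12
Reactants: 21 tricyclic aldehyde
Product: 22 tricyclic carboxylic acid
Conditions: NaClO2, NaH2PO4, 2-methyl-2-butene (20 equiv), t-BuOH/H2O, 0 °C
Reagents that add atoms: sodium chlorite, [Na+].[O-]Cl=O
Why: Pinnick oxidation converts the hindered neopentyl-type aldehyde into the acid without affecting the alkene, and the large excess of 2-methyl-2-butene intercepts hypochlorous acid before it can oxidise the sulfide.

Step 13
Reactants: 22 tricyclic carboxylic acid
Product: 23 tricyclic methyl ester
Conditions: Me3SiCHN2, MeOH/toluene (1:4), 0 °C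
Reagents that add atoms: trimethylsilyldiazomethane, C[Si](C)(C)C=[N+]=[N-]
Why: O-Methylation of the carboxylic acid with trimethylsilyldiazomethane avoids any substitution at the hindered quaternary carboxyl carbon and needs no base or acid that could move the alkene.

Step 14
Reactants: 23 tricyclic methyl ester
Product: 24 methyl (1S,5S,6R,8aS)-5-alkyl-1,5,6-trimethyl-1,2,3,5,6,7,8,8a-octahydronaphthalene-1-carboxylate
Conditions: Raney Ni (W-2, deactivated by reflux in acetone), EtOH, rt → 50 °C
Reagents that add atoms: none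
Why: Raney-nickel hydrogenolysis of both C–S bonds (reductive desulfurisation) turns C20 into the methyl group on C9 and C6 into a methylene and so releases ring B, the nickel being deactivated with acetone so that the hindered trisubstituted C1=C10 alkene is neither reduced nor moved; no stereocentre of the target is touched.

Step 15
Reactants: 24 octalin ester
Product: 25 silyl ether of the target enone
Conditions: Rh2(cap)4 (dirhodium tetrakis(caprolactamate), 1 mol %), t-BuOOH (5 equiv), NaHCO3, CH2Cl2, rt
Reagents that add atoms: tert-butyl hydroperoxide, CC(C)(C)OO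
Why: Allylic oxidation with tert-butyl hydroperoxide and Rh2(cap)4 proceeds by hydrogen abstraction from the allylic methylene attached to the CH end of the trisubstituted alkene (C2), as in the conversion of Δ5-steroids into 7-ketones, and gives the Δ1(10)-2-one, the tertiary allylic C5–H being shielded by the adjacent quaternary C4 and keeping its configuration under the nearly neutral conditions.

Step 16
Reactants: 25 silyl ether of the target enone
Product: 26 target CNP0157174.1
Conditions: HF·pyridine, pyridine/THF, 0 °C → rt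
Reagents that add atoms: none
Why: Desilylation with buffered HF·pyridine frees the primary C15 alcohol under non-basic conditions, so the enone is not deconjugated and the γ-centre C5 is not epimerised.

**Compound list** ("alkyl" in the step lines = (3R)-5-[(tert-butyldiphenylsilyl)oxy]-3-methylpentyl)

1 | (R)-citronellol, (3R)-3,7-dimethyloct-6-en-1-ol | OCC[C@H](C)CCC=C(C)C | starting material
2 | tert-butyl{[(3R)-3,7-dimethyloct-6-en-1-yl]oxy}diphenylsilane | CC(C)(C)[Si](OCC[C@H](C)CCC=C(C)C)(c1ccccc1)c1ccccc1 | intermediate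
3 | (4R)-6-[(tert-butyldiphenylsilyl)oxy]-4-methylhexanal | CC(C)(C)[Si](OCC[C@H](C)CCC=O)(c1ccccc1)c1ccccc1 | intermediate
4 | (4R)-6-[(tert-butyldiphenylsilyl)oxy]-4-methylhexanoic acid | CC(C)(C)[Si](OCC[C@H](C)CCC(=O)O)(c1ccccc1)c1ccccc1 | intermediate
5 | (4R)-6-[(tert-butyldiphenylsilyl)oxy]-4-methylhexanoyl hypoiodite | CC(C)(C)[Si](OCC[C@H](C)CCC(=O)OI)(c1ccccc1)c1ccccc1 | intermediate
6 | tert-butyl{[(3S)-5-iodo-3-methylpentyl]oxy}diphenylsilane | CC(C)(C)[Si](OCC[C@H](C)CCI)(c1ccccc1)c1ccccc1 | intermediate
7 | thian-4-one (tetrahydro-4H-thiopyran-4-one) | O=C1CCSCC1 | starting material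
8 | 2-chlorothian-4-one (racemic) | O=C1CCSC(Cl)C1 | intermediate
9 | 2,3-dihydro-4H-thiopyran-4-one | O=C1C=CSCC1 | intermediate
10 | lithium 2H-thiopyran-4-olate (α′-enolate of 9) | [Li+].[O-]C1=CCSC=C1 | intermediate
11 | 3-{(3R)-5-[(tert-butyldiphenylsilyl)oxy]-3-methylpentyl}-2,3-dihydro-4H-thiopyran-4-one (both C3 epimers) | O=C1C=CSCC1CC[C@@H](C)CCO[Si](c1ccccc1)(c1ccccc1)C(C)(C)C | intermediate
12 | tert-butyl[(3-{(3R)-5-[(tert-butyldiphenylsilyl)oxy]-3-methylpentyl}-2H-thiopyran-4-yl)oxy]dimethylsilane | CC(C)(C)[Si](C)(C)OC1=C(CC[C@@H](C)CCO[Si](c2ccccc2)(c2ccccc2)C(C)(C)C)CSC=C1 | intermediate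
13 | (E)-but-2-enal (crotonaldehyde) | C/C=C/C=O | starting material
14 | (1R,4R,7S,8R)-5-[(tert-butyldimethylsilyl)oxy]-4-{(3R)-5-[(tert-butyldiphenylsilyl)oxy]-3-methylpentyl}-8-methyl-2-thiabicyclo[2.2.2]oct-5-ene-7-carbaldehyde (7-CHO endo, 8-CH3 exo) | O=C[C@@H]1[C@@H](C)[C@@]2(CC[C@@H](C)CCO[Si](c3ccccc3)(c3ccccc3)C(C)(C)C)CS[C@@H]1C=C2O[Si](C)(C)C(C)(C)C | intermediate
15 | (1R,4R,7S,8R)-4-{(3R)-5-[(tert-butyldiphenylsilyl)oxy]-3-methylpentyl}-8-methyl-5-oxo-2-thiabicyclo[2.2.2]octane-7-carbaldehyde (7-CHO endo, 8-CH3 exo) | O=C[C@@H]1[C@@H](C)[C@@]2(CC[C@@H](C)CCO[Si](c3ccccc3)(c3ccccc3)C(C)(C)C)CS[C@@H]1CC2=O | intermediate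
16 | (1S,4R,8R)-4-{(3R)-5-[(tert-butyldiphenylsilyl)oxy]-3-methylpentyl}-8-methyl-2-thiabicyclo[2.2.2]octan-5-one (8-CH3 exo) | C1[C@@H](C)[C@@]2(CC[C@@H](C)CCO[Si](c3ccccc3)(c3ccccc3)C(C)(C)C)CS[C@@H]1CC2=O | intermediate
17 | potassium (1S,4R,8R)-4-{(3R)-5-[(tert-butyldiphenylsilyl)oxy]-3-methylpentyl}-8-methyl-2-thiabicyclo[2.2.2]oct-5-en-5-olate | C1[C@@H](C)[C@@]2(CC[C@@H](C)CCO[Si](c3ccccc3)(c3ccccc3)C(C)(C)C)CS[C@@H]1C=C2[O-].[K+] | intermediate
18 | (1S,4R,8R)-4-{(3R)-5-[(tert-butyldiphenylsilyl)oxy]-3-methylpentyl}-8-methyl-2-thiabicyclo[2.2.2]oct-5-en-5-yl trifluoromethanesulfonate | C1[C@@H](C)[C@@]2(CC[C@@H](C)CCO[Si](c3ccccc3)(c3ccccc3)C(C)(C)C)CS[C@@H]1C=C2OS(=O)(=O)C(F)(F)F | intermediate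
19 | (1S,4R,8R)-4-{(3R)-5-[(tert-butyldiphenylsilyl)oxy]-3-methylpentyl}-5-ethenyl-8-methyl-2-thiabicyclo[2.2.2]oct-5-ene | C1[C@@H](C)[C@@]2(CC[C@@H](C)CCO[Si](c3ccccc3)(c3ccccc3)C(C)(C)C)CS[C@@H]1C=C2C=C | intermediate
20 | methacrolein (2-methylprop-2-enal) | CC(=C)C=O | starting material
21 | tricyclic aldehyde: Δ1(10)-octalin skeleton of the target with sulfur joining C6 and C20 on the α face; 4β-CHO, 4α-CH3, 5β-H, 8α-CH3, 9β-[(3R)-5-(tert-butyldiphenylsilyloxy)-3-methylpentyl] | O=C[C@@]1(C)CCC=C2[C@@H]1[C@@H]3C[C@@H](C)[C@@]2(CC[C@@H](C)CCO[Si](c4ccccc4)(c4ccccc4)C(C)(C)C)CS3 | intermediate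
22 | tricyclic acid: as 21 with 4β-CO2H | OC(=O)[C@@]1(C)CCC=C2[C@@H]1[C@@H]3C[C@@H](C)[C@@]2(CC[C@@H](C)CCO[Si](c4ccccc4)(c4ccccc4)C(C)(C)C)CS3 | intermediate
23 | tricyclic methyl ester: as 21 with 4β-CO2CH3 | COC(=O)[C@@]1(C)CCC=C2[C@@H]1[C@@H]3C[C@@H](C)[C@@]2(CC[C@@H](C)CCO[Si](c4ccccc4)(c4ccccc4)C(C)(C)C)CS3 | intermediate
24 | methyl (1S,5S,6R,8aS)-5-{(3R)-5-[(tert-butyldiphenylsilyl)oxy]-3-methylpentyl}-1,5,6-trimethyl-1,2,3,5,6,7,8,8a-octahydronaphthalene-1-carboxylate | COC(=O)[C@@]1(C)CCC=C2[C@@H]1CC[C@@H](C)[C@]2(C)CC[C@@H](C)CCO[Si](c3ccccc3)(c3ccccc3)C(C)(C)C | intermediate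
25 | methyl (1S,5S,6R,8aS)-5-{(3R)-5-[(tert-butyldiphenylsilyl)oxy]-3-methylpentyl}-1,5,6-trimethyl-3-oxo-1,2,3,5,6,7,8,8a-octahydronaphthalene-1-carboxylate | COC(=O)[C@@]1(C)CC(=O)C=C2[C@@H]1CC[C@@H](C)[C@]2(C)CC[C@@H](C)CCO[Si](c3ccccc3)(c3ccccc3)C(C)(C)C | intermediate
26 | CNP0157174.1, methyl (1S,5S,6R,8aS)-5-[(3R)-5-hydroxy-3-methylpentyl]-1,5,6-trimethyl-3-oxo-1,2,3,5,6,7,8,8a-octahydronaphthalene-1-carboxylate (4S,5S,8R,9S,13R in target numbering) | COC(=O)[C@@]1(C)CC(=O)C=C2[C@@H]1CC[C@@H](C)[C@]2(C)CC[C@@H](C)CCO | target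

**Step count**
Total: 16 steps. Longest linear sequence: 15 steps (steps 1–3 and 5–16).

**Steps most likely to fail, with fallbacks**

Step 7 (proposed new method). What may go wrong: the fully substituted diene terminus reacts too slowly with the β-substituted enal, so that uncatalysed or hetero-Diels–Alder pathways compete, or endo and facial control erode. The fallback uses known chemistry, sets out from 12 and comes back at 14 (hydrolysed to 15 as in step 7); it replaces catalyst control by a covalent auxiliary. Diene 12 is combined with commercial (S)-4-benzyl-3-[(E)-but-2-enoyl]-1,3-oxazolidin-2-one and Et2AlCl (1.4 equiv, CH2Cl2, −78 °C; Evans aluminium-chelate Diels–Alder reaction). This should give the endo N-acyloxazolidinone cycloadduct F1 by attack on the Re face at C3 of the crotonyl unit, the face left open by the benzyl group in the chelate. LiBH4 (THF, MeOH, 0 °C) removes the auxiliary reductively to give the primary alcohol F2, and Parikh–Doering oxidation (SO3·pyridine, DMSO, iPr2NEt) returns the aldehyde 14.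

Step 8. What may go wrong: binding of the thioether to rhodium stalls the decarbonylation, or the alkylrhodium intermediate loses the β-sulfur and the bicycle opens. The fallback sets out from 15 and comes back at 16; it replaces metal-mediated decarbonylation by radical decarboxylation. Pinnick oxidation of 15 (NaClO2, NaH2PO4, 2-methyl-2-butene) should give the keto acid F3. This is converted with oxalyl chloride and then sodium 2-thioxopyridin-1-olate into the Barton ester F4, which is photolysed with a large excess of tert-butyl thiol in benzene to give 16. The excess thiol is there so that hydrogen transfer to the C7 radical outruns the reversible β-scission of the C6–S bond.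

Step 5. What may go wrong: retro-thia-Michael opening of the β-thio enolate 10 on warming competes with the slow alkylation by an unactivated primary iodide, and some O-alkylation occurs. The fallback sets out from 6 and comes back at 11; it alkylates a stabilised enolate and dehydrogenates afterwards. Commercial methyl 4-oxothiane-3-carboxylate is alkylated with 6 (K2CO3, acetone, reflux) to the quaternary β-keto ester F5. Krapcho demethoxycarbonylation (LiCl, wet DMSO, 150 °C) gives the 3-alkylthian-4-one F6. Kinetic enolisation toward the CH2 side and Mukaiyama dehydrogenation (LiN(iPr)2, THF, −78 °C; then N-tert-butylbenzenesulfinimidoyl chloride) introduce the C5=C6 double bond and give 11.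

Further compounds
F1 | step 7 | (S)-4-benzyl-3-{[(1R,4R,7S,8R)-5-(tert-butyldimethylsilyloxy)-4-{(3R)-5-[(tert-butyldiphenylsilyl)oxy]-3-methylpentyl}-8-methyl-2-thiabicyclo[2.2.2]oct-5-en-7-yl]carbonyl}-1,3-oxazolidin-2-one (7-acyl endo, 8-CH3 exo) | O=C(N1C(=O)OC[C@@H]1Cc1ccccc1)[C@@H]2[C@@H](C)[C@@]3(CC[C@@H](C)CCO[Si](c4ccccc4)(c4ccccc4)C(C)(C)C)CS[C@@H]2C=C3O[Si](C)(C)C(C)(C)C
F2 | step 7 | [5-(tert-butyldimethylsilyloxy)-4-{(3R)-5-[(tert-butyldiphenylsilyl)oxy]-3-methylpentyl}-8-methyl-2-thiabicyclo[2.2.2]oct-5-en-7-yl]methanol (7-CH2OH endo, 8-CH3 exo; ring configuration as in 14) | OC[C@@H]1[C@@H](C)[C@@]2(CC[C@@H](C)CCO[Si](c3ccccc3)(c3ccccc3)C(C)(C)C)CS[C@@H]1C=C2O[Si](C)(C)C(C)(C)C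
F3 | step 8 | 4-{(3R)-5-[(tert-butyldiphenylsilyl)oxy]-3-methylpentyl}-8-methyl-5-oxo-2-thiabicyclo[2.2.2]octane-7-carboxylic acid (7-CO2H endo, 8-CH3 exo; ring configuration as in 15) | OC(=O)[C@@H]1[C@@H](C)[C@@]2(CC[C@@H](C)CCO[Si](c3ccccc3)(c3ccccc3)C(C)(C)C)CS[C@@H]1CC2=O
F4 | step 8 | 2-thioxopyridin-1(2H)-yl ester of F3 (Barton ester) | S=C1C=CC=CN1OC(=O)[C@@H]2[C@@H](C)[C@@]3(CC[C@@H](C)CCO[Si](c4ccccc4)(c4ccccc4)C(C)(C)C)CS[C@@H]2CC3=O
F5 | step 5 | methyl 3-{(3R)-5-[(tert-butyldiphenylsilyl)oxy]-3-methylpentyl}-4-oxothiane-3-carboxylate (both C3 epimers) | COC(=O)C1(CC[C@@H](C)CCO[Si](c2ccccc2)(c2ccccc2)C(C)(C)C)CSCCC1=O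
F6 | step 5 | 3-{(3R)-5-[(tert-butyldiphenylsilyl)oxy]-3-methylpentyl}thian-4-one (both C3 epimers) | O=C1CCSCC1CC[C@@H](C)CCO[Si](c2ccccc2)(c2ccccc2)C(C)(C)C
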